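The CH2 that links the cyclopentane to the six-membered trione ring is read as a former aldehyde carbon. The cyclopentane CH that carries it then sits α to a formyl group and next to the ring carbinol carbon (C–OH, CH3), an aldol relationship inside the five-membered ring. The key step is a D-proline-catalysed 5-enolexo aldol cyclisation of an acyclic keto aldehyde, (S)-6-oxo-3-isopropenylheptanal, obtained by cleaving the cyclohexene ring of (S)-limonene. It closes the cyclopentane and sets both new stereocentres against the isopropenyl-bearing one. The aldehyde is joined in the same flask to the preformed gem-diprenyl benzoyl trione ring by Knoevenagel condensation and Hantzsch ester reduction.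

Key step: step 4

Remark: 3, 8 and 9 are drawn as single enol tautomers of equilibrating β-triketone systems, the C=C geometry of 8 is left open because it is reduced at once, and 5 is used as its cis/trans epoxide mixture because both isomers give 6.

Step 1
Reactants: 1 2,4,6-trihydroxybenzophenone; 2 prenyl bromide (2 equiv)
Product: 3 2-benzoyl-3,5-dihydroxy-6,6-bis(3-methylbut-2-en-1-yl)cyclohexa-2,4-dien-1-one
Conditions: NaOMe (2 equiv), MeOH, 0 °C to rt
Reagents that add atoms: none
Why: Dearomative double C-alkylation (allylic SN2) of the phloroglucinol anion, in which the second prenyl group enters at the carbon already prenylated to give the gem-diprenyl enolised trione with one ring C–H left; the protic solvent and the soft allylic bromide favour C- over O-alkylation, and no stereocentre is formed.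

Step 2
Reactants: 4 (S)-(−)-limonene
Product: 5 (4S)-limonene 1,2-oxide (cis/trans mixture at the epoxide)
Conditions: mCPBA (1.0 equiv), CH2Cl2, 0 °C
Reagents that add atoms: mCPBA (SMILES: O=C(OO)c1cccc(Cl)c1)
Why: Prilezhaev epoxidation is selective for the more electron-rich trisubstituted ring alkene over the 1,1-disubstituted isopropenyl group, and the epoxide configuration is irrelevant because both epoxide carbons become carbonyl carbons.

Step 3
Reactants: 5 (4S)-limonene 1,2-oxide
Product: 6 (3S)-6-oxo-3-(prop-1-en-2-yl)heptanal
Conditions: H5IO6, THF/H2O, 0 °C to rt
Reagents that add atoms: water (SMILES: O)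
Why: Periodic acid hydrolyses the epoxide to the 1,2-diol and cleaves it in the same pot (Malaprade glycol cleavage) to the keto aldehyde; the isopropenyl-bearing centre is not α to a carbonyl and is carried through unchanged.

Step 4
Reactants: 6 (3S)-6-oxo-3-(prop-1-en-2-yl)heptanal; 3 2-benzoyl-3,5-dihydroxy-6,6-bis(3-methylbut-2-en-1-yl)cyclohexa-2,4-dien-1-one
Product: 9 hypercalin B, via hydroxy aldehyde 7 (not isolated), via alkylidene trione 8 (not isolated)
Conditions: D-proline (20 mol %), CH2Cl2, 0 °C to rt; then 3, Hantzsch ester (1.1 equiv), rt
Reagents that add atoms: none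
Why: D-Proline condenses with the aldehyde of 6 (faster than with the methyl ketone) to the (E)-enamine, whose α-carbon adds to the ketone carbonyl through the transition state of proline aldol catalysis in which the carboxylic acid hydrogen-bonds to the ketone oxygen, and hydrolysis releases hydroxy aldehyde 7. The closest known reaction type is the proline-catalysed enolexo aldolisation of dicarbonyl compounds, and the closure is 5-(enolexo)-exo-trig. The ring CH that carries the formyl group is set by the catalyst (D-proline is the enantiomer that delivers the ketone to the enamine face giving R) and reinforced by the substrate, since that face is anti to the isopropenyl group on the neighbouring fixed S centre; the carbinol centre is set by the hydrogen-bonded transition state, which holds the ketone oxygen on the enamine side and so places OH cis to CHO. The step needs the aldehyde to act as donor and the ketone as acceptor, which enamine catalysis secures (hydroxide would enolise the ketone instead), and it needs the aldol to survive without dehydration, which the mild carboxylic acid catalyst at or below room temperature and the immediate consumption of 7 favour. In the second stage the same catalyst mediates Knoevenagel condensation of 7 with the acidic ring C–H of 3 to the quinone-methide-like alkylidene trione 8, which the Hantzsch ester reduces by hydride transfer to the exocyclic carbon (three-component reductive alkylation of a cyclic 1,3-dione), giving 9 without touching the three stereocentres.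

Compound list
1 | 2,4,6-trihydroxybenzophenone (phlorobenzophenone) | O=C(c1ccccc1)c1c(O)cc(O)cc1O | starting material
2 | prenyl bromide (1-bromo-3-methylbut-2-ene) | CC(C)=CCBr | starting material
3 | 2-benzoyl-3,5-dihydroxy-6,6-bis(3-methylbut-2-en-1-yl)cyclohexa-2,4-dien-1-one (enolised 2-benzoyl-4,4-diprenylcyclohexane-1,3,5-trione, one free ring C–H between the enolic carbons) | O=C(c1ccccc1)C1=C(O)C=C(O)C(CC=C(C)C)(CC=C(C)C)C1=O | intermediate
4 | (S)-(−)-limonene | CC1=CC[C@H](CC1)C(C)=C | starting material
5 | (4S)-limonene 1,2-oxide, cis/trans mixture at the epoxide | CC(=C)[C@H]1CCC2(C)OC2C1 | intermediate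
6 | (3S)-6-oxo-3-(prop-1-en-2-yl)heptanal | C=C(C)[C@@H](CCC(C)=O)CC=O | intermediate
7 | (1R,2S,5S)-2-hydroxy-2-methyl-5-(prop-1-en-2-yl)cyclopentane-1-carbaldehyde (OH cis to CHO, CHO trans to isopropenyl) | C=C(C)[C@H]1CC[C@](C)(O)[C@@H]1C=O | intermediate
8 | 2-benzoyl-3-hydroxy-6-{[(1R,2S,5S)-2-hydroxy-2-methyl-5-(prop-1-en-2-yl)cyclopentyl]methylidene}-4,4-bis(3-methylbut-2-en-1-yl)cyclohex-2-ene-1,5-dione | C=C(C)[C@H]1CC[C@](C)(O)[C@@H]1C=C1C(=O)C(CC=C(C)C)(CC=C(C)C)C(O)=C(C(=O)c2ccccc2)C1=O | intermediate
9 | hypercalin B, 2-benzoyl-3,5-dihydroxy-4-{[(1R,2S,5S)-2-hydroxy-2-methyl-5-(prop-1-en-2-yl)cyclopentyl]methyl}-6,6-bis(3-methylbut-2-en-1-yl)cyclohexa-2,4-dien-1-one | C=C(C)[C@H]1CC[C@](C)(O)[C@@H]1CC1=C(O)C(CC=C(C)C)(CC=C(C)C)C(=O)C(C(=O)c2ccccc2)=C1O | target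

Total step count: 4. Longest linear sequence: 3 steps (4 to 5 to 6 to 9); the second branch (1 to 3) is one step.

Steps most likely to fail

Step 4. The tertiary aldol may dehydrate to the conjugated cyclopentene carbaldehyde, revert by retro-aldol, or epimerise at the formyl-bearing carbon under amine catalysis before it is captured. The fallback sets out from 6 and accepts the dehydration. Piperidine/AcOH in refluxing benzene should give the aldol condensation product (5R)-2-methyl-5-(prop-1-en-2-yl)cyclopent-1-ene-1-carbaldehyde F1. Weitz–Scheffer epoxidation (H2O2, NaOH, MeOH, 0 °C) on the face anti to the isopropenyl group should give the epoxy aldehyde F2. Reductive cleavage of its Cα–O bond with SmI2 (THF/MeOH, −90 °C), followed by protonation of the enolate to the more stable isomer (CHO trans to isopropenyl, cis to OH), should return the route at 7. Isolated 7 is then carried to 9 by the second stage of step 4 run on its own (3, D-proline, Hantzsch ester).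

Step 1. Alkylation at the second free ring carbon (3,5-dialkylation), O-prenylation and over-alkylation may compete with gem-dialkylation. The fallback sets out from 1 and reverses the order of events. Compound 1 is reductively alkylated with 7 (made as in the first stage of step 4; proline, Hantzsch ester, CH2Cl2) to the aromatic cyclopentylmethyl phlorobenzophenone F3. Its single remaining ring C–H is then prenylated twice with 2 (aq. KOH, 0 °C), the bulky cyclopentylmethyl group steering the second prenyl group to the same carbon. This comes back to the route at 9.

Step 3. The acidic one-pot hydrolysis/cleavage may cause rearrangement of the epoxide to a ketone, or acid-catalysed self-condensation of the keto aldehyde. The fallback sets out from 5 and separates the two events. Hydrolysis in dilute aqueous H2SO4/THF should converge both epoxide isomers by trans-diaxial opening on the diol (1R,2R,4S)-1-methyl-4-(prop-1-en-2-yl)cyclohexane-1,2-diol F4. Glycol cleavage with NaIO4 in neutral aqueous THF then comes back to the route at 6.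

Further compounds
F1 | step 4 | (5R)-2-methyl-5-(prop-1-en-2-yl)cyclopent-1-ene-1-carbaldehyde | C=C(C)[C@H]1CCC(C)=C1C=O
F2 | step 4 | (1R,2R,5S)-5-methyl-2-(prop-1-en-2-yl)-6-oxabicyclo[3.1.0]hexane-1-carbaldehyde (epoxide anti to isopropenyl) | C=C(C)[C@H]1CC[C@]2(C)O[C@]12C=O
F3 | step 1 | (3-{[(1R,2S,5S)-2-hydroxy-2-methyl-5-(prop-1-en-2-yl)cyclopentyl]methyl}-2,4,6-trihydroxyphenyl)(phenyl)methanone | C=C(C)[C@H]1CC[C@](C)(O)[C@@H]1Cc1c(O)cc(O)c(C(=O)c2ccccc2)c1O
F4 | step 3 | (1R,2R,4S)-1-methyl-4-(prop-1-en-2-yl)cyclohexane-1,2-diol | CC(=C)[C@H]1CC[C@@](C)(O)[C@H](O)C1
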